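**Plan**

1. Retrosynthesis (target numbered as a bicyclo[3.2.1]octan-8-one): the allyl group is traced back to a CH2CHO arm and the C2 alcohol to a ketone; then the bonds C8–C1 and C2–C3 are cut together.
2. Enabling feature: C1 carries the bridging ketone carbon C8, a methoxy group and the oxygenated C2. This is the 2-acyl-2-alkoxy ketone pattern left by a 1,2-acyl shift. The cyclopentanone ring C1–C8–C5–C6–C7 is therefore read as a ring-contracted 2-oxygenated 3-methoxycyclohex-2-enone, and the ring C1–C2–C3–C4–C5–C8 closes when the enol carbon (C2) attacks an acetal carbon (C3) of a two-carbon arm on C5.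
3. Precursor: cyclohexenone 15 with two identical CH2CH(OMe)2 arms on the future C5 (one becomes C4–C3, the other the allyl group) and a silyl group on the enol oxygen that is shed in the key step.
4. Forward order: cyclohexenone ring (organocatalytic annulation), two arms, oxidation of the enone to the silyloxy methoxy enone, aryl group, then the cascade that forms the cyclopentanone and the six-membered ring together, then arm to allyl and ketone to alcohol.
5. Stereochemistry: C6 (methyl) from the organocatalyst; C7 (aryl) trans to it in the arylation; C5, C1 and C3 in the key step by relay from C6 and C7; C2 by a reagent-controlled reduction.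

Key step: step 9

Remark: the sense of induction in step 1 is taken from the usual steric model for diarylprolinol silyl ether iminium ions (attack anti to the shielding group), which pairs the (R)-catalyst with (S)-4.

**Step 1**
Reactants: 1 (E)-but-2-enal; 2 tert-butyl 3-oxobutanoate
Product: 4 (5S)-5-methylcyclohex-2-en-1-one, via Michael adduct 3 (not isolated)
Conditions: (R)-2-{bis[3,5-bis(trifluoromethyl)phenyl][(trimethylsilyl)oxy]methyl}pyrrolidine (10 mol %), toluene, rt; then TsOH·H2O (20 mol %), 80 °C
Reagents that add atoms: none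
Why: Iminium-ion Michael addition of the β-keto ester to the enal sets the methyl-bearing stereocentre by attack anti to the shielding group of the catalyst, and acid then brings about intramolecular aldol condensation, ester cleavage and decarboxylation (Robinson-type annulation).

**Step 2**
Reactants: 4 (5S)-5-methylcyclohex-2-en-1-one
Product: 6 (5S)-5-methyl-6,6-di(prop-2-en-1-yl)cyclohex-2-en-1-one, via monoallyl enone 5 (not isolated)
Conditions: LiN(iPr)2 (1.1 equiv), THF, −78 °C; allyl bromide, −78 → 0 °C; recool, LiN(iPr)2 (1.2 equiv), DMPU; allyl bromide, −78 °C → rt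
Reagents that add atoms: allyl bromide, C=CCBr
Why: Kinetic α′-deprotonation gives the cross-conjugated lithium enolate, which is C-allylated twice at C-6 (enolate alkylation); the second allylation removes the transient C-6 stereocentre, so no selectivity is needed.

**Step 3**
Reactants: 6 (5S)-5-methyl-6,6-di(prop-2-en-1-yl)cyclohex-2-en-1-one
Product: 8 (5S)-6,6-bis(2,2-dimethoxyethyl)-5-methylcyclohex-2-en-1-one, via dialdehyde 7 (not isolated)
Conditions: O3 (2 equiv, dosed), CH2Cl2, −78 °C; Me2S, → rt; then HC(OMe)3, pyridinium p-toluenesulfonate (cat.), rt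
Reagents that add atoms: ozone, [O-][O+]=O; trimethyl orthoformate, COC(OC)OC
Why: The electron-rich monosubstituted alkenes should be ozonised before the electron-poor enone double bond (ozonolysis with reductive work-up), and the orthoformate then masks both aldehydes as dimethyl acetals.

**Step 4**
Reactants: 8 (5S)-6,6-bis(2,2-dimethoxyethyl)-5-methylcyclohex-2-en-1-one
Product: 9 (1S,4S,6S)-3,3-bis(2,2-dimethoxyethyl)-4-methyl-7-oxabicyclo[4.1.0]heptan-2-one
Conditions: 30 % aq. H2O2, NaOH (cat.), MeOH, 0 °C
Reagents that add atoms: hydrogen peroxide, OO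
Why: Weitz–Scheffer nucleophilic epoxidation of the enone, expected anti to the methyl group, leaves the acetals untouched; either epoxide face would converge in step 6.

**Step 5**
Reactants: 9 (1S,4S,6S)-3,3-bis(2,2-dimethoxyethyl)-4-methyl-7-oxabicyclo[4.1.0]heptan-2-one
Product: 10 (2S,3R,5S)-6,6-bis(2,2-dimethoxyethyl)-2-hydroxy-3-methoxy-5-methylcyclohexan-1-one
Conditions: MeOH, 10-camphorsulfonic acid (5 mol %), 0 °C
Reagents that add atoms: methanol, CO
Why: Acid-catalysed epoxide methanolysis should open the ring with inversion at the carbon remote from the carbonyl group (the α-carbon is deactivated towards cationic opening), while the dimethyl acetals persist in methanol.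

**Step 6**
Reactants: 10 (2S,3R,5S)-6,6-bis(2,2-dimethoxyethyl)-2-hydroxy-3-methoxy-5-methylcyclohexan-1-one
Product: 12 (5S)-6,6-bis(2,2-dimethoxyethyl)-2-hydroxy-3-methoxy-5-methylcyclohex-2-en-1-one, via 1,2-dione 11 (not isolated)
Conditions: Dess–Martin periodinane (1.3 equiv), pyridine, CH2Cl2, 0 °C → rt; SiO2
Reagents that add atoms: none
Why: Dess–Martin oxidation of the acyloin gives the 1,2-dione, which can enolise only towards the methoxy-bearing carbon (the other α-carbon is quaternary) and should be obtained as the hydrogen-bonded diosphenol; the stereocentres from steps 4 and 5 are removed here.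

**Step 7**
Reactants: 12 (5S)-6,6-bis(2,2-dimethoxyethyl)-2-hydroxy-3-methoxy-5-methylcyclohex-2-en-1-one
Product: 13 (5S)-2-{[tert-butyl(dimethyl)silyl]oxy}-6,6-bis(2,2-dimethoxyethyl)-3-methoxy-5-methylcyclohex-2-en-1-one
Conditions: tBuMe2SiCl, imidazole, DMF, rt
Reagents that add atoms: tert-butyldimethylsilyl chloride, CC(C)(C)[Si](C)(C)Cl
Why: Silylation of the acidic enol hydroxyl (silyl ether formation) installs the oxygen-bound group that is to drive and then leave in the acyl shift of step 9.

**Step 8**
Reactants: 13 (5S)-2-{[tert-butyl(dimethyl)silyl]oxy}-6,6-bis(2,2-dimethoxyethyl)-3-methoxy-5-methylcyclohex-2-en-1-one; 14 5-bromo-1,2,3-trimethoxybenzene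
Product: 15 (4R,5S)-2-{[tert-butyl(dimethyl)silyl]oxy}-6,6-bis(2,2-dimethoxyethyl)-3-methoxy-5-methyl-4-(3,4,5-trimethoxyphenyl)cyclohex-2-en-1-one
Conditions: Pd(OAc)2 (5 mol %), tBu3P·HBF4 (10 mol %), LiN(SiMe3)2 (2.2 equiv), toluene, 50 °C
Reagents that add atoms: none
Why: Palladium-catalysed γ-arylation of the lithium dienolate of the vinylogous ester: C-6 is quaternary and C-2 fully substituted, so only C-4 can couple, and the aryl group should enter anti to the neighbouring methyl group (trans, also the thermodynamic isomer since C-4 stays epimerisable).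

**Step 9**
Reactants: 15 (4R,5S)-2-{[tert-butyl(dimethyl)silyl]oxy}-6,6-bis(2,2-dimethoxyethyl)-3-methoxy-5-methyl-4-(3,4,5-trimethoxyphenyl)cyclohex-2-en-1-one
Product: 16 (1S,3R,5R,6S,7R)-5-(2,2-dimethoxyethyl)-1,3-dimethoxy-6-methyl-7-(3,4,5-trimethoxyphenyl)bicyclo[3.2.1]octane-2,8-dione
Conditions: Me3SiOTf (20 mol %), 2,6-di-tert-butyl-4-methylpyridine (30 mol %), CH2Cl2, −78 → −20 °C
Reagents that add atoms: none
Why: Proposed new method: Me3SiOTf ionises one dimethyl acetal to an oxocarbenium ion that is attacked by C-2 of 15, the α-carbon of a push–pull enol ether (the site at which ascorbate-type 2-oxy-3-alkoxy enones are C-alkylated), and the O-methyl oxocarbenium ion left at C-3 is discharged by a 1,2-shift of the ring acyl carbon C-1 from C-2 to C-3, the silyloxy oxygen becoming the new ketone and the silyl group leaving as tBuMe2SiOMe. The closest known reaction types are the Mukaiyama-type addition of enol ethers to acetals for the first bond and, for the second, the acyloin (α-ketol) ring contraction of 2-alkyl-2-hydroxycyclohexane-1,3-diones (humulone to isohumulone) and the acyl-shift rearrangement of α,β-epoxy ketones, here made irreversible by the O-methyl group. The first bond closes a five-membered ring in a 5-exo-trig mode at the oxocarbenium carbon (a bicyclo[3.2.1]octan-8-one with the carbonyl still bound to the enol carbon), and the acyl shift then contracts the original cyclohexenone to the cyclopentanone and widens the new five-membered ring to the six-membered ring, so both rings of 16 come from one cyclisation and one shift. C-5 of 16 is fixed by the choice between the two diastereotopic arms, because only the arm cis to the methyl group can bridge to the enol carbon with methyl and aryl equatorial whereas the trans arm would hold the aryl group syn-1,3-diaxial to the new bridge; C-1 follows from the suprafacial shift within the bicycle, and C-3 from the exo orientation of the oxocarbenium methoxy group, away from the three-atom bridge. The step needs C- over O-alkylation (an O-alkylated mixed acetal would re-ionise), attack at C-2 rather than C-3 of 15 (attack at C-3 would leave a cation next to the ketone) and acyl rather than alkyl migration (the usual course of acyloin contractions, the alkyl shift leading to a more strained bicyclo[2.2.2]octane-2,3-dione).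

**Step 10**
Reactants: 16 (1S,3R,5R,6S,7R)-5-(2,2-dimethoxyethyl)-1,3-dimethoxy-6-methyl-7-(3,4,5-trimethoxyphenyl)bicyclo[3.2.1]octane-2,8-dione
Product: 17 (1S,3R,5R,6S,7R)-1,3-dimethoxy-6-methyl-5-(2-oxoethyl)-7-(3,4,5-trimethoxyphenyl)bicyclo[3.2.1]octane-2,8-dione
Conditions: CF3CO2H–H2O (9:1), CH2Cl2, 0 °C
Reagents that add atoms: water, O
Why: Acid-catalysed acetal hydrolysis unmasks the aldehyde of the remaining arm; the non-enolisable 1,3-dione and the methyl ethers should be inert to aqueous acid.

**Step 11**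
Reactants: 17 (1S,3R,5R,6S,7R)-1,3-dimethoxy-6-methyl-5-(2-oxoethyl)-7-(3,4,5-trimethoxyphenyl)bicyclo[3.2.1]octane-2,8-dione
Product: 18 (1S,3R,5S,6S,7R)-1,3-dimethoxy-6-methyl-5-(prop-2-en-1-yl)-7-(3,4,5-trimethoxyphenyl)bicyclo[3.2.1]octane-2,8-dione
Conditions: Ph3PCH3Br (1.1 equiv), KN(SiMe3)2 (1.05 equiv), THF, 0 °C; then 17, −78 → 0 °C
Reagents that add atoms: methyltriphenylphosphonium bromide, C[P+](c1ccccc1)(c1ccccc1)c1ccccc1.[Br-]
Why: Wittig methylenation with one equivalent of ylide at low temperature should take the aldehyde in preference to the hindered C-2 ketone and the bridging C-8 ketone, giving the allyl group; C-3 next to the C-2 ketone can only equilibrate towards its equatorial methoxy epimer, the one required.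

**Step 12**
Reactants: 18 (1S,3R,5S,6S,7R)-1,3-dimethoxy-6-methyl-5-(prop-2-en-1-yl)-7-(3,4,5-trimethoxyphenyl)bicyclo[3.2.1]octane-2,8-dione
Product: 19 (1R,2R,3R,5S,6S,7R)-2-hydroxy-1,3-dimethoxy-6-methyl-5-(prop-2-en-1-yl)-7-(3,4,5-trimethoxyphenyl)bicyclo[3.2.1]octan-8-one
Conditions: (S)-1-methyl-3,3-diphenyltetrahydro-1H,3H-pyrrolo[1,2-c][1,3,2]oxazaborole ((S)-Me-CBS, 1.0 equiv), catecholborane (2 equiv), toluene, −78 → −40 °C; MeOH, pH 7 buffer
Reagents that add atoms: none
Why: Corey–Bakshi–Shibata reduction: the (S)-oxazaborolidine should bind the C-2 carbonyl oxygen anti to the quaternary C-1 and deliver hydride to the face that gives the (2R) axial alcohol, overriding the substrate preference for attack syn to C-8, while the C-8 ketone between two quaternary carbons and the alkene (no free borane) stay untouched.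

**Compound list**

1 | (E)-but-2-enal | C/C=C/C=O | starting material
2 | tert-butyl 3-oxobutanoate | CC(=O)CC(=O)OC(C)(C)C | starting material
3 | tert-butyl (3S)-2-acetyl-3-methyl-5-oxopentanoate (mixture at C-2) | O=CC[C@H](C)C(C(C)=O)C(=O)OC(C)(C)C | intermediate
4 | (5S)-5-methylcyclohex-2-en-1-one | O=C1C=CC[C@H](C)C1 | intermediate
5 | (5S,6R)-5-methyl-6-(prop-2-en-1-yl)cyclohex-2-en-1-one | O=C1C=CC[C@H](C)[C@H]1CC=C | intermediate
6 | (5S)-5-methyl-6,6-di(prop-2-en-1-yl)cyclohex-2-en-1-one | O=C1C=CC[C@H](C)C1(CC=C)CC=C | intermediate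
7 | 2,2'-[(6S)-6-methyl-2-oxocyclohex-3-ene-1,1-diyl]diacetaldehyde | O=C1C=CC[C@H](C)C1(CC=O)CC=O | intermediate
8 | (5S)-6,6-bis(2,2-dimethoxyethyl)-5-methylcyclohex-2-en-1-one | O=C1C=CC[C@H](C)C1(CC(OC)OC)CC(OC)OC | intermediate
9 | (1S,4S,6S)-3,3-bis(2,2-dimethoxyethyl)-4-methyl-7-oxabicyclo[4.1.0]heptan-2-one | O=C1[C@H]2O[C@H]2C[C@H](C)C1(CC(OC)OC)CC(OC)OC | intermediate
10 | (2S,3R,5S)-6,6-bis(2,2-dimethoxyethyl)-2-hydroxy-3-methoxy-5-methylcyclohexan-1-one | O=C1[C@@H](O)[C@H](OC)C[C@H](C)C1(CC(OC)OC)CC(OC)OC | intermediate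
11 | (4S,6R)-3,3-bis(2,2-dimethoxyethyl)-6-methoxy-4-methylcyclohexane-1,2-dione | O=C1C(=O)[C@H](OC)C[C@H](C)C1(CC(OC)OC)CC(OC)OC | intermediate
12 | (5S)-6,6-bis(2,2-dimethoxyethyl)-2-hydroxy-3-methoxy-5-methylcyclohex-2-en-1-one | O=C1C(O)=C(OC)C[C@H](C)C1(CC(OC)OC)CC(OC)OC | intermediate
13 | (5S)-2-{[tert-butyl(dimethyl)silyl]oxy}-6,6-bis(2,2-dimethoxyethyl)-3-methoxy-5-methylcyclohex-2-en-1-one | O=C1C(O[Si](C)(C)C(C)(C)C)=C(OC)C[C@H](C)C1(CC(OC)OC)CC(OC)OC | intermediate
14 | 5-bromo-1,2,3-trimethoxybenzene | COc1cc(Br)cc(OC)c1OC | starting material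
15 | (4R,5S)-2-{[tert-butyl(dimethyl)silyl]oxy}-6,6-bis(2,2-dimethoxyethyl)-3-methoxy-5-methyl-4-(3,4,5-trimethoxyphenyl)cyclohex-2-en-1-one | O=C1C(O[Si](C)(C)C(C)(C)C)=C(OC)[C@@H](c2cc(OC)c(OC)c(OC)c2)[C@H](C)C1(CC(OC)OC)CC(OC)OC | intermediate
16 | (1S,3R,5R,6S,7R)-5-(2,2-dimethoxyethyl)-1,3-dimethoxy-6-methyl-7-(3,4,5-trimethoxyphenyl)bicyclo[3.2.1]octane-2,8-dione | COC(OC)C[C@@]12C[C@@H](OC)C(=O)[C@@](OC)(C1=O)[C@@H](c1cc(OC)c(OC)c(OC)c1)[C@@H]2C | intermediate
17 | (1S,3R,5R,6S,7R)-1,3-dimethoxy-6-methyl-5-(2-oxoethyl)-7-(3,4,5-trimethoxyphenyl)bicyclo[3.2.1]octane-2,8-dione | O=CC[C@@]12C[C@@H](OC)C(=O)[C@@](OC)(C1=O)[C@@H](c1cc(OC)c(OC)c(OC)c1)[C@@H]2C | intermediate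
18 | (1S,3R,5S,6S,7R)-1,3-dimethoxy-6-methyl-5-(prop-2-en-1-yl)-7-(3,4,5-trimethoxyphenyl)bicyclo[3.2.1]octane-2,8-dione | C=CC[C@@]12C[C@@H](OC)C(=O)[C@@](OC)(C1=O)[C@@H](c1cc(OC)c(OC)c(OC)c1)[C@@H]2C | intermediate
19 | (1R,2R,3R,5S,6S,7R)-2-hydroxy-1,3-dimethoxy-6-methyl-5-(prop-2-en-1-yl)-7-(3,4,5-trimethoxyphenyl)bicyclo[3.2.1]octan-8-one | C=CC[C@@]12C[C@@H](OC)[C@@H](O)[C@@](OC)(C1=O)[C@@H](c1cc(OC)c(OC)c(OC)c1)[C@@H]2C | target

Total step count: 12. Longest linear sequence: 12 steps (1 and 2 to 19).

**Steps most likely to fail**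

Step 9. The cascade may stop after the first C–C bond, with capture of the intermediate oxocarbenium ion or loss of the benzylic proton next to it outrunning the 1,2-acyl shift. Attack through the methoxy-bearing enol carbon is a second possible diversion. The fallback separates the two bond formations and uses known reaction types. It sets out from 15: TiCl4 (1.1 equiv) in CH2Cl2 at −78 °C with aqueous work-up should give, by a Mukaiyama-type acetal cyclisation, the bridged silyloxy dione F1. Bu4NF in THF at 0 °C then frees the tertiary alkoxide, which should undergo the base-mediated acyloin ring contraction of the humulone type to the hydroxy dione F2. Methylation of the tertiary hydroxyl with MeOTf and 2,6-di-tert-butyl-4-methylpyridine returns to the route at 16.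

Step 12. Hydride delivery from the more open face syn to C-8 may compete with the reagent-controlled mode, giving poor facial selectivity at C-2. The fallback accepts the substrate preference and inverts afterwards. It sets out from 18: Luche reduction (NaBH4, CeCl3·7H2O, MeOH, −40 °C) should give the equatorial alcohol F3. Mitsunobu reaction with 4-nitrobenzoic acid, PPh3 and diisopropyl azodicarboxylate in toluene brings the nucleophile in from that same open face and should give the inverted 4-nitrobenzoate F4. Brief methanolysis (K2CO3, 0.2 equiv, MeOH, 0 °C) returns to the route at 19.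

Step 5. Under the acidic conditions the β-methoxy ketone may lose methanol by elimination to the unsubstituted diosphenol, or the epoxide may open at the wrong carbon. The fallback reaches the same enol by way of a vinylogous ester. It sets out from 9: isomerisation of the epoxy ketone with Pd(PPh3)4 and 1,2-bis(diphenylphosphino)ethane in toluene at 80 °C should give the 1,3-dione F5. O-Methylation with Me2SO4 and K2CO3 in acetone, at the oxygen remote from the quaternary carbon, should give the vinylogous ester F6. α-Hydroxylation of its enol ether double bond with dimethyldioxirane in acetone at −20 °C returns to the route at 12.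

**Further compounds**

F1 | step 9 | (1S,3R,4S,5R,7R)-1-{[tert-butyl(dimethyl)silyl]oxy}-5-(2,2-dimethoxyethyl)-7-methoxy-4-methyl-3-(3,4,5-trimethoxyphenyl)bicyclo[3.2.1]octane-2,8-dione | O=C1[C@@]2(O[Si](C)(C)C(C)(C)C)C(=O)[C@@H](c3cc(OC)c(OC)c(OC)c3)[C@H](C)[C@]1(CC(OC)OC)C[C@H]2OC
F2 | step 9 | (1S,3R,5R,6S,7R)-5-(2,2-dimethoxyethyl)-1-hydroxy-3-methoxy-6-methyl-7-(3,4,5-trimethoxyphenyl)bicyclo[3.2.1]octane-2,8-dione | COC(OC)C[C@@]12C[C@@H](OC)C(=O)[C@@](O)(C1=O)[C@@H](c1cc(OC)c(OC)c(OC)c1)[C@@H]2C
F3 | step 12 | (1R,2S,3R,5S,6S,7R)-2-hydroxy-1,3-dimethoxy-6-methyl-5-(prop-2-en-1-yl)-7-(3,4,5-trimethoxyphenyl)bicyclo[3.2.1]octan-8-one | C=CC[C@@]12C[C@@H](OC)[C@H](O)[C@@](OC)(C1=O)[C@@H](c1cc(OC)c(OC)c(OC)c1)[C@@H]2C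
F4 | step 12 | (1R,2R,3R,5S,6S,7R)-1,3-dimethoxy-6-methyl-8-oxo-5-(prop-2-en-1-yl)-7-(3,4,5-trimethoxyphenyl)bicyclo[3.2.1]octan-2-yl 4-nitrobenzoate | C=CC[C@@]12C[C@@H](OC)[C@@H](OC(=O)c3ccc(cc3)[N+](=O)[O-])[C@@](OC)(C1=O)[C@@H](c1cc(OC)c(OC)c(OC)c1)[C@@H]2C
F5 | step 5 | (5S)-4,4-bis(2,2-dimethoxyethyl)-5-methylcyclohexane-1,3-dione | O=C1CC(=O)C[C@H](C)C1(CC(OC)OC)CC(OC)OC
F6 | step 5 | (5S)-6,6-bis(2,2-dimethoxyethyl)-3-methoxy-5-methylcyclohex-2-en-1-one | O=C1C=C(OC)C[C@H](C)C1(CC(OC)OC)CC(OC)OC
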